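**Retrosynthetic overview**
- The target comes from Lindlar semihydrogenation of its side-chain alkyne analogue; the alkyne serves as an oxidation-proof mask of the Z-alkene.
- The 4,5-trans/5,6-cis triol comes from anti-hydrolysis (water at C4) of a cis-4,5-epoxy-6-hydroxy-6-alkylcyclohex-2-enone.
- The epoxy-quinol comes from a one-flask, metal-free, chiral aryl-iodane-catalysed hydroxylative dearomatisation of a 2-alkylphenol (sets C6), followed by OH-directed epoxidation (sets C4 and C5).
- The carbocycle is the benzene ring of o-cresol, so no ring-forming step is needed; the only ring made is the oxirane, which is opened in the next step.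
- The 2-(nonadec-10-ynyl)phenol comes from benzylic C-alkylation of the o-cresol dianion with octadec-9-ynyl bromide, itself from dec-1-yne and 1,8-dibromooctane.

Assumption: reagents, catalysts and solvents carry no compound numbers; only starting materials, intermediates and products are numbered.
Assumption: the sense of induction of the iodoarene catalyst cannot be predicted with certainty; the antipode that delivers 9 is fixed in a pilot run, and the route is written for it.

**Step 1**
Reactants: 1 dec-1-yne; 2 1,8-dibromooctane
Product: 4 octadec-9-yn-1-yl bromide (1-bromooctadec-9-yne), via lithium decynide 3 (not isolated)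
Conditions: n-BuLi, THF, −78 → 0 °C; then 2 (4 equiv), DMPU, 0 °C → rt
Reagents that add atoms: none
Why: SN2 alkylation of a lithium acetylide with a large excess of a primary α,ω-dibromide gives the mono-alkylated bromoalkyne (excess 2 is distilled off); no stereocenter is formed.

**Step 2**
Reactants: 5 o-cresol; 4 octadec-9-yn-1-yl bromide
Product: 7 2-(nonadec-10-yn-1-yl)phenol, via dimetalated o-cresol 6 (not isolated)
Conditions: 5 (1.5 equiv), n-BuLi/KOtBu (3.0 equiv each), heptane, reflux, 3 h; then THF, −78 °C, 4 (1.0 equiv), → rt; aqueous work-up
Reagents that add atoms: none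
Why: Lateral (benzylic) metalation of o-cresol with the Lochmann–Schlosser superbase gives an O,C-dianion whose benzylic carbanion is far more nucleophilic than the phenoxide, so the primary bromide is C-alkylated by SN2 at −78 °C before propargylic deprotonation or E2 can compete; no stereocenter is formed.

**Step 3**
Reactants: 7 2-(nonadec-10-yn-1-yl)phenol
Product: 9 (1R,2R,6R)-2-hydroxy-2-(nonadec-10-yn-1-yl)-7-oxabicyclo[4.1.0]hept-4-en-3-one, via (6R)-o-quinol 8 (not isolated)
Conditions: 2,2'-diiodo-1,1'-binaphthyl-3,3'-dicarboxylic acid (15 mol%, enantiomer chosen for the 6R configuration of 8), mCPBA (3.2 equiv, pre-stirred with the catalyst 1 h), Na2HPO4, CH2Cl2, 0 °C; 7 added by syringe pump over 10 h (final 0.01 M); then aq. Na2S2O3/NaHCO3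
Reagents that add atoms: mCPBA, O=C(OO)c1cccc(Cl)c1
Why: Proposed new method: mCPBA oxidises the diiodide in situ to a C2-symmetric bis(benziodoxolone-type) λ5-iodane, phenol 7 exchanges onto I(V), and oxygen is transferred within the complex (ligand coupling, [2,3]-type) to the alkyl-bearing ortho carbon inside the biaryl pocket, which sets C6 as R and enforces ortho rather than para oxygenation, while mCPBA re-oxidises the I(III) left behind. Because 7 is fed slowly into excess peracid, quinol 8 stays at low-mM concentration, so its second-order Diels–Alder dimerisation should be outrun by the pseudo-first-order hydroxyl-directed (Henbest) epoxidation of the γ,δ-alkene, delivered syn to the tertiary OH and anti to the C19 chain (C4 R, C5 R). The closest known reactions are the stoichiometric hydroxylative phenol dearomatisation of 2-alkylphenols with chiral biaryl λ5-iodanes and the iodoarene/mCPBA-catalysed dearomatisation–epoxidation of 2-methyl-1-naphthol; new here are catalytic turnover with high ee on a phenol with no blocking substituent and the kinetic interception of a dimerisation-prone quinol.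

**Step 4**
Reactants: 9 (1R,2R,6R)-2-hydroxy-2-(nonadec-10-yn-1-yl)-7-oxabicyclo[4.1.0]hept-4-en-3-one
Product: 10 (4S,5R,6R)-4,5,6-trihydroxy-6-(nonadec-10-yn-1-yl)cyclohex-2-en-1-one
Conditions: HClO4 (5 mol%), THF/H2O 3:1, 0 °C → rt
Reagents that add atoms: water, O
Why: Acid-catalysed anti (SN2-like, trans-diaxial) hydrolysis of the vinyl epoxide, with water entering at C4 (allylic, less hindered, remote from the electron-withdrawing neopentyl-like C6 carbinol) with inversion, so C4 becomes S with its OH trans to the C5–OH, while C5 and C6 are untouched and the quaternary C6 blocks aromatisation.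

**Step 5**
Reactants: 10 (4S,5R,6R)-4,5,6-trihydroxy-6-(nonadec-10-yn-1-yl)cyclohex-2-en-1-one
Product: 11 (4S,5R,6R)-4,5,6-trihydroxy-6-[(10Z)-nonadec-10-en-1-yl]cyclohex-2-en-1-one
Conditions: H2 (1 atm), Lindlar catalyst (Pd/CaCO3, Pb-poisoned), quinoline, EtOAc, rt; stopped at 1.0 equiv H2
Reagents that add atoms: none
Why: Lindlar semihydrogenation delivers H2 syn to the alkyne on poisoned Pd to give only the Z-alkene; the alkyne out-competes the conjugated enone for the catalyst, so the ring C=C and the allylic C–O bond survive when uptake is stopped at one equivalent.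

**Compound list**
1 | dec-1-yne | CCCCCCCCC#C | starting material
2 | 1,8-dibromooctane | BrCCCCCCCCBr | starting material
3 | lithium dec-1-yn-1-ide (not isolated) | [Li]C#CCCCCCCCC | intermediate
4 | octadec-9-yn-1-yl bromide (1-bromooctadec-9-yne) | CCCCCCCCC#CCCCCCCCCBr | intermediate
5 | o-cresol (2-methylphenol) | Cc1ccccc1O | starting material
6 | O,C-dimetalated o-cresol, written as dipotassium 2-methanidylphenolate (not isolated) | [K+].[K+].[CH2-]c1ccccc1[O-] | intermediate
7 | 2-(nonadec-10-yn-1-yl)phenol | CCCCCCCCC#CCCCCCCCCCc1ccccc1O | intermediate
8 | (6R)-6-hydroxy-6-(nonadec-10-yn-1-yl)cyclohexa-2,4-dien-1-one (not isolated) | CCCCCCCCC#CCCCCCCCCC[C@]1(O)C(=O)C=CC=C1 | intermediate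
9 | (1R,2R,6R)-2-hydroxy-2-(nonadec-10-yn-1-yl)-7-oxabicyclo[4.1.0]hept-4-en-3-one, i.e. the (4R,5R,6R)-4,5-epoxy-6-hydroxycyclohex-2-enone with the epoxide cis to the OH | CCCCCCCCC#CCCCCCCCCC[C@]1(O)C(=O)C=C[C@H]2O[C@@H]12 | intermediate
10 | (4S,5R,6R)-4,5,6-trihydroxy-6-(nonadec-10-yn-1-yl)cyclohex-2-en-1-one | CCCCCCCCC#CCCCCCCCCC[C@]1(O)C(=O)C=C[C@H](O)[C@H]1O | intermediate
11 | (4S,5R,6R)-4,5,6-trihydroxy-6-[(10Z)-nonadec-10-en-1-yl]cyclohex-2-en-1-one (CNP0077460.1) | CCCCCCCC/C=C\CCCCCCCCC[C@]1(O)C(=O)C=C[C@H](O)[C@H]1O | target

**Step count and risks**
Total step count: 5. Longest linear sequence: 5 (steps 1–5; o-cresol enters at step 2).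

The three steps most likely to fail are steps 3, 4 and 2.

Step 3 is the proposed new reaction and the main risk. It can fail through low ee, through oxygenation at the free ortho C–H (giving a catechol or o-quinone), through [4+2] dimerisation of quinol 8, or through opening of 9 by m-chlorobenzoic acid. The fallback uses known chemistry and abandons both catalysis and the one-flask cascade. It sets out from 7, which is treated at −40 → −20 °C in CH2Cl2 with a stoichiometric amount of a preformed, isolated, axially chiral C2-symmetric 2,2'-bis(iodyl)-1,1'-biaryl (a bis-λ5-iodane made by dimethyldioxirane oxidation of the resolved diiodide), with no peracid present. This reagent-controlled hydroxylative dearomatisation is established for 2-alkylphenols and gives a cold, dilute solution of 8. Without concentration, that solution is treated with mCPBA/Na2HPO4 for the hydroxyl-directed epoxidation, and the sequence comes back to the route at 9. No new compound is made on this path (F0). The ee can be upgraded by recrystallising triol 10.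

Step 4 can fail through attack at C5 instead of C4, conjugate addition of water, or acid-promoted α-ketol or epoxide rearrangement of the sensitive epoxy-enone. The fallback replaces bimolecular acid hydrolysis by hydroxyl-directed delivery of a carboxylate. It sets out from 9, which is treated with Ti(OiPr)4 and benzoic acid in CH2Cl2 at rt. The titanium is bound by the C6–OH and the epoxide oxygen and directs benzoate to the distal carbon C4 with inversion, as in the C3-selective opening of 2,3-epoxy alcohols. This gives (1S,5R,6R)-5,6-dihydroxy-5-(nonadec-10-yn-1-yl)-4-oxocyclohex-2-en-1-yl benzoate F1. Mild methanolysis (cat. K2CO3, MeOH, 0 °C) then returns to the route at 10.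

Step 2 can fail because the superbasic dianion may attack propargylic C–H bonds or cause E2 of the bromide. The fallback avoids the superbase and makes the same benzylic C–C bond by copper catalysis. It sets out from 4, which is coupled with commercial 2-methoxybenzylmagnesium chloride (cat. Li2CuCl4, THF, 0 °C, Kochi-type sp3–sp3 coupling) to give 1-methoxy-2-(nonadec-10-yn-1-yl)benzene F2. SN2 O-demethylation with NaSEt in DMF at 120 °C (no Lewis acid that could haloborate the alkyne) then returns to the route at 7, at the cost of one extra step.

**Further compounds**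
F0 | step 3 | none | none
F1 | step 4 | (1S,5R,6R)-5,6-dihydroxy-5-(nonadec-10-yn-1-yl)-4-oxocyclohex-2-en-1-yl benzoate | CCCCCCCCC#CCCCCCCCCC[C@]1(O)C(=O)C=C[C@H](OC(=O)c2ccccc2)[C@H]1O
F2 | step 2 | 1-methoxy-2-(nonadec-10-yn-1-yl)benzene | CCCCCCCCC#CCCCCCCCCCc1ccccc1OC
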